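**Retrosynthetic overview**
1. Feature: the lactone ring O1–C2(=O)–C3(OH)=C4(Ar)–C5(H)(CH2Ar') holds an (R)-3-aryllactic acid (O1, C5, its benzylic CH2, and C4 as the former carboxyl carbon; D-tyrosine with OH for NH2) that is O-acylated by a two-carbon glycolyl unit (C2, C3–O).
2. C4–aryl bond: Suzuki coupling of the C4 enol triflate of a 3-benzyloxytetronic acid with a silylated 4-hydroxyphenylboronic acid; the benzyl and silyl groups are removed last.
3. C3–C4 bond: Dieckmann condensation of the O-(benzyloxy)acetyl methyl ester; this closes the furanone ring, the only ring made (both benzene rings are bought).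
4. Prenyl group: aromatic Claisen shift of a 1,1-dimethylallyl aryl ether; C5–O bond: diazotisation of D-tyrosine with retention.

Key step: step 8

Remark: the 3-hydroxyfuranone is handled as the enol tautomer drawn in the target SMILES; 3-chloro-3-methylbut-1-yne and [4-(tert-butyldimethylsilyloxy)phenyl]boronic acid are taken as catalogue chemicals.

**Step 1**
Reactants: 1 D-tyrosine
Product: 4 (R)-2-hydroxy-3-(4-hydroxyphenyl)propanoic acid, via diazonium carboxylate 2 (not isolated), via α-lactone 3 (not isolated)
Conditions: NaNO2, 1 M H2SO4 aq., 0 °C to rt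
Reagents that add atoms: water, SMILES O
Why: Nitrous acid deamination (diazotisation) of the α-amino acid, in which the neighbouring carboxylate displaces N2 from 2 with inversion to give α-lactone 3 and water opens it at the same carbon with a second inversion, so the C–O bond forms with net retention and 4 keeps the (R) configuration.

**Step 2**
Reactants: 4 (R)-2-hydroxy-3-(4-hydroxyphenyl)propanoic acid
Product: 5 methyl (R)-2-hydroxy-3-(4-hydroxyphenyl)propanoate
Conditions: MeOH, H2SO4 (cat.), reflux
Reagents that add atoms: methanol, SMILES CO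
Why: Fischer esterification of the carboxylic acid, which leaves the phenol, the secondary alcohol and the stereocentre untouched.

**Step 3**
Reactants: 5 methyl (R)-2-hydroxy-3-(4-hydroxyphenyl)propanoate; 6 3-chloro-3-methylbut-1-yne
Product: 7 methyl (R)-2-hydroxy-3-[4-(2-methylbut-3-yn-2-yloxy)phenyl]propanoate
Conditions: DBU, CuCl2·2H2O (cat.), MeCN, 0 °C
Reagents that add atoms: none
Why: Copper-catalysed propargylic substitution (O-alkylation of the phenoxide by the tertiary propargylic chloride through a copper acetylide), the standard way to aryl 1,1-dimethylpropargyl ethers, in which the much less acidic secondary alcohol is not deprotonated and does not compete.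

**Step 4**
Reactants: 7 methyl (R)-2-hydroxy-3-[4-(2-methylbut-3-yn-2-yloxy)phenyl]propanoate
Product: 8 methyl (R)-2-hydroxy-3-[4-(2-methylbut-3-en-2-yloxy)phenyl]propanoate
Conditions: H2 (1 atm), 5% Pd/CaCO3 poisoned with Pb(OAc)2, quinoline, EtOAc, rt
Reagents that add atoms: none
Why: Semi-hydrogenation of the terminal alkyne over lead-poisoned palladium should stop at the alkene and gives the 1,1-dimethylallyl ether needed for the sigmatropic shift.

**Step 5**
Reactants: 8 methyl (R)-2-hydroxy-3-[4-(2-methylbut-3-en-2-yloxy)phenyl]propanoate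
Product: 10 methyl (R)-2-hydroxy-3-[4-hydroxy-3-(3-methylbut-2-en-1-yl)phenyl]propanoate, via ortho-dienone 9 (not isolated)
Conditions: PhNEt2, 130 °C
Reagents that add atoms: none
Why: Aromatic Claisen rearrangement, in which the [3,3] shift carries the allyl unit to the ortho carbon with transposition of its ends to give dienone 9, whose tautomerisation restores the phenol with a linear 3-methylbut-2-enyl group; the para position is blocked and the two ortho positions are equivalent, so one regioisomer is expected.

**Step 6**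
Reactants: 10 methyl (R)-2-hydroxy-3-[4-hydroxy-3-(3-methylbut-2-en-1-yl)phenyl]propanoate
Product: 11 methyl (R)-3-[4-(tert-butyldimethylsilyloxy)-3-(3-methylbut-2-en-1-yl)phenyl]-2-hydroxypropanoate
Conditions: TBSCl (1.05 equiv), imidazole, CH2Cl2, 0 °C
Reagents that add atoms: tert-butyldimethylsilyl chloride, SMILES CC(C)(C)[Si](C)(C)Cl
Why: Silylation of the phenol, which as the more acidic hydroxyl reacts much faster with TBSCl/imidazole than the electron-poor secondary alcohol next to the ester, so one equivalent at 0 °C should protect the phenol alone.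

**Step 7**
Reactants: 11 methyl (R)-3-[4-(tert-butyldimethylsilyloxy)-3-(3-methylbut-2-en-1-yl)phenyl]-2-hydroxypropanoate; 12 (benzyloxy)acetyl chloride
Product: 13 methyl (R)-2-[(benzyloxy)acetoxy]-3-[4-(tert-butyldimethylsilyloxy)-3-(3-methylbut-2-en-1-yl)phenyl]propanoate
Conditions: pyridine, DMAP (cat.), CH2Cl2, 0 °C to rt
Reagents that add atoms: none
Why: DMAP-catalysed acylation of the secondary alcohol by the acid chloride (nucleophilic acyl substitution), which does not touch the C–H bond at the stereocentre.

**Step 8**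
Reactants: 13 methyl (R)-2-[(benzyloxy)acetoxy]-3-[4-(tert-butyldimethylsilyloxy)-3-(3-methylbut-2-en-1-yl)phenyl]propanoate
Product: 15 (R)-3-(benzyloxy)-5-[4-(tert-butyldimethylsilyloxy)-3-(3-methylbut-2-en-1-yl)benzyl]-4-hydroxyfuran-2(5H)-one, via lithium tetronate 14 (not isolated)
Conditions: LiN(SiMe3)2 (2.2 equiv), THF, −78 °C; then 1 M HCl
Reagents that add atoms: none
Why: LiN(SiMe3)2 removes a proton from the (benzyloxy)acetyl CH2, with lithium held between the benzyloxy oxygen and the acyl carbonyl, and the glycolate enolate adds to the methyl ester carbonyl of the same molecule; loss of methoxide forms the C3–C4 bond, and the second equivalent of base converts the β-keto lactone at once into the stabilised tetronate 14, so the closure is not reversed. This is a Dieckmann (intramolecular Claisen) condensation of an O-acyl α-hydroxy ester, the established entry to 5-substituted tetronic acids. The ring closed is the five-membered lactone (O1, C2, C3, C4, C5), by 5-exo-trig attack of C3 on the C4 carbonyl. No stereocentre is created: C5 comes from D-tyrosine and none of its four bonds is broken. The selectivity needed is deprotonation at the acyl CH2 and not at the C5 methine next to the methyl ester, which would erode the configuration or start a 1,2-acyl shift; the unhindered, chelation-activated CH2 is reached far more easily by the bulky amide at −78 °C than the tertiary C–H flanked by the benzyl and acyloxy groups, and the fast ring closure consumes the enolate before proton exchange can occur.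

**Step 9**
Reactants: 15 (R)-3-(benzyloxy)-5-[4-(tert-butyldimethylsilyloxy)-3-(3-methylbut-2-en-1-yl)benzyl]-4-hydroxyfuran-2(5H)-one
Product: 16 (R)-4-(benzyloxy)-2-[4-(tert-butyldimethylsilyloxy)-3-(3-methylbut-2-en-1-yl)benzyl]-5-oxo-2,5-dihydrofuran-3-yl trifluoromethanesulfonate
Conditions: Tf2O, iPr2NEt, CH2Cl2, −78 °C
Reagents that add atoms: trifluoromethanesulfonic anhydride, SMILES O=S(=O)(OS(=O)(=O)C(F)(F)F)C(F)(F)F
Why: O-Sulfonylation of the tetronic acid at the C4 enol oxygen, the usual site for tetronates, gives the vinylogous acyl triflate, and the hindered amine at −78 °C should not remove the C5 proton.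

**Step 10**
Reactants: 16 the C4 triflate; 17 [4-(tert-butyldimethylsilyloxy)phenyl]boronic acid
Product: 18 (R)-3-(benzyloxy)-5-[4-(tert-butyldimethylsilyloxy)-3-(3-methylbut-2-en-1-yl)benzyl]-4-[4-(tert-butyldimethylsilyloxy)phenyl]furan-2(5H)-one
Conditions: Pd(PPh3)4 (5 mol%), K3PO4, 1,4-dioxane/H2O (20:1), 50 °C
Reagents that add atoms: none
Why: Suzuki–Miyaura coupling, in which zerovalent palladium inserts into the C4–O bond of the electron-poor enol triflate, the boronate transfers the aryl group and reductive elimination forms the C4–aryl bond; a mild phosphate base with little water at moderate temperature is chosen to spare the C5 stereocentre, the triflate and the aryl silyl ethers.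

**Step 11**
Reactants: 18 the 3-benzyloxy-4-arylfuranone
Product: 20 (R)-5-[4-(tert-butyldimethylsilyloxy)-3-(3-methylbut-2-en-1-yl)benzyl]-4-[4-(tert-butyldimethylsilyloxy)phenyl]-3-hydroxyfuran-2(5H)-one, via dichloroboryl enol ether 19 (not isolated)
Conditions: BCl3, C6HMe5, CH2Cl2, −78 °C; then Et3N/MeOH, −78 °C
Reagents that add atoms: none
Why: Lewis-acid cleavage of the benzyl enol ether, in which BCl3 binds the C3 oxygen next to the lactone carbonyl, pentamethylbenzene traps the benzyl cation by Friedel–Crafts alkylation before it can attack the prenyl group, and the boryl ether 19 is methanolysed in a buffered quench; both phenols stay silylated so that no free ortho-prenylphenol can cyclise, and hydrogen gas is avoided because of the prenyl double bond.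

**Step 12**
Reactants: 20 the bis-silyl ether
Product: 21 (R)-3-hydroxy-4-(4-hydroxyphenyl)-5-[4-hydroxy-3-(3-methylbut-2-en-1-yl)benzyl]furan-2(5H)-one
Conditions: Bu4NF, AcOH, THF, 0 °C to rt
Reagents that add atoms: none
Why: Fluoride-induced cleavage of both aryl silyl ethers, driven by the strong Si–F bond, with acetic acid keeping the medium near neutral so that the C5 proton of the butenolide is not exchanged.

**Compound list**
1 | D-tyrosine | N[C@H](Cc1ccc(O)cc1)C(=O)O | starting material
2 | (R)-1-carboxylato-2-(4-hydroxyphenyl)ethanediazonium (diazonium carboxylate) | N#[N+][C@H](Cc1ccc(O)cc1)C(=O)[O-] | intermediate (not isolated)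
3 | (S)-3-(4-hydroxybenzyl)oxiran-2-one (α-lactone) | O=C1O[C@H]1Cc2ccc(O)cc2 | intermediate (not isolated)
4 | (R)-2-hydroxy-3-(4-hydroxyphenyl)propanoic acid | Oc1ccc(C[C@@H](O)C(=O)O)cc1 | intermediate
5 | methyl (R)-2-hydroxy-3-(4-hydroxyphenyl)propanoate | Oc1ccc(C[C@@H](O)C(=O)OC)cc1 | intermediate
6 | 3-chloro-3-methylbut-1-yne | CC(C)(Cl)C#C | starting material
7 | methyl (R)-2-hydroxy-3-[4-(2-methylbut-3-yn-2-yloxy)phenyl]propanoate | C#CC(C)(C)Oc1ccc(C[C@@H](O)C(=O)OC)cc1 | intermediate
8 | methyl (R)-2-hydroxy-3-[4-(2-methylbut-3-en-2-yloxy)phenyl]propanoate | C=CC(C)(C)Oc1ccc(C[C@@H](O)C(=O)OC)cc1 | intermediate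
9 | methyl (2R)-2-hydroxy-3-[3-(3-methylbut-2-en-1-yl)-4-oxocyclohexa-1,5-dien-1-yl]propanoate (ortho-dienone, both epimers at the ring carbon) | O=C1C=CC(C[C@@H](O)C(=O)OC)=CC1CC=C(C)C | intermediate (not isolated)
10 | methyl (R)-2-hydroxy-3-[4-hydroxy-3-(3-methylbut-2-en-1-yl)phenyl]propanoate | CC(C)=CCc1cc(C[C@@H](O)C(=O)OC)ccc1O | intermediate
11 | methyl (R)-3-[4-(tert-butyldimethylsilyloxy)-3-(3-methylbut-2-en-1-yl)phenyl]-2-hydroxypropanoate | CC(C)=CCc1cc(C[C@@H](O)C(=O)OC)ccc1O[Si](C)(C)C(C)(C)C | intermediate
12 | (benzyloxy)acetyl chloride | ClC(=O)COCc1ccccc1 | starting material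
13 | methyl (R)-2-[(benzyloxy)acetoxy]-3-[4-(tert-butyldimethylsilyloxy)-3-(3-methylbut-2-en-1-yl)phenyl]propanoate | CC(C)=CCc1cc(C[C@@H](OC(=O)COCc2ccccc2)C(=O)OC)ccc1O[Si](C)(C)C(C)(C)C | intermediate
14 | lithium (R)-4-(benzyloxy)-2-[4-(tert-butyldimethylsilyloxy)-3-(3-methylbut-2-en-1-yl)benzyl]-5-oxo-2,5-dihydrofuran-3-olate (lithium tetronate) | CC(C)=CCc1cc(C[C@H]2OC(=O)C(OCc3ccccc3)=C2[O-])ccc1O[Si](C)(C)C(C)(C)C.[Li+] | intermediate (not isolated)
15 | (R)-3-(benzyloxy)-5-[4-(tert-butyldimethylsilyloxy)-3-(3-methylbut-2-en-1-yl)benzyl]-4-hydroxyfuran-2(5H)-one | CC(C)=CCc1cc(C[C@H]2OC(=O)C(OCc3ccccc3)=C2O)ccc1O[Si](C)(C)C(C)(C)C | intermediate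
16 | (R)-4-(benzyloxy)-2-[4-(tert-butyldimethylsilyloxy)-3-(3-methylbut-2-en-1-yl)benzyl]-5-oxo-2,5-dihydrofuran-3-yl trifluoromethanesulfonate | CC(C)=CCc1cc(C[C@H]2OC(=O)C(OCc3ccccc3)=C2OS(=O)(=O)C(F)(F)F)ccc1O[Si](C)(C)C(C)(C)C | intermediate
17 | [4-(tert-butyldimethylsilyloxy)phenyl]boronic acid | CC(C)(C)[Si](C)(C)Oc1ccc(B(O)O)cc1 | starting material
18 | (R)-3-(benzyloxy)-5-[4-(tert-butyldimethylsilyloxy)-3-(3-methylbut-2-en-1-yl)benzyl]-4-[4-(tert-butyldimethylsilyloxy)phenyl]furan-2(5H)-one | CC(C)=CCc1cc(C[C@H]2OC(=O)C(OCc3ccccc3)=C2c2ccc(O[Si](C)(C)C(C)(C)C)cc2)ccc1O[Si](C)(C)C(C)(C)C | intermediate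
19 | (R)-5-[4-(tert-butyldimethylsilyloxy)-3-(3-methylbut-2-en-1-yl)benzyl]-4-[4-(tert-butyldimethylsilyloxy)phenyl]-3-(dichloroboryloxy)furan-2(5H)-one | CC(C)=CCc1cc(C[C@H]2OC(=O)C(OB(Cl)Cl)=C2c2ccc(O[Si](C)(C)C(C)(C)C)cc2)ccc1O[Si](C)(C)C(C)(C)C | intermediate (not isolated)
20 | (R)-5-[4-(tert-butyldimethylsilyloxy)-3-(3-methylbut-2-en-1-yl)benzyl]-4-[4-(tert-butyldimethylsilyloxy)phenyl]-3-hydroxyfuran-2(5H)-one | CC(C)=CCc1cc(C[C@H]2OC(=O)C(O)=C2c2ccc(O[Si](C)(C)C(C)(C)C)cc2)ccc1O[Si](C)(C)C(C)(C)C | intermediate
21 | (R)-3-hydroxy-4-(4-hydroxyphenyl)-5-[4-hydroxy-3-(3-methylbut-2-en-1-yl)benzyl]furan-2(5H)-one | CC(C)=CCc1cc(C[C@H]2OC(=O)C(O)=C2c2ccc(O)cc2)ccc1O | target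

**Step count**
Total steps: 12. Longest linear sequence: 12 steps (1 to 21); compounds 6, 12 and 17 are bought.

**Steps most likely to fail**

Step 8 (Dieckmann closure). The base may remove the C5 methine proton instead of the acyl CH2 proton, which would lower the enantiomeric purity or start a 1,2-acyl migration. Condensation between two molecules may also compete with ring closure. The fallback makes the C3–C4 bond between two molecules and closes the O1–C2 bond afterwards. It sets out from 11. Silylation with Et3SiCl and imidazole gives methyl (R)-3-[4-(tert-butyldimethylsilyloxy)-3-(3-methylbut-2-en-1-yl)phenyl]-2-(triethylsilyloxy)propanoate F1. Methyl (benzyloxy)acetate, deprotonated with LiN(iPr)2 in THF at −78 °C and used in excess, is acylated by F1 (crossed Claisen condensation) to give methyl (4R)-2-(benzyloxy)-5-[4-(tert-butyldimethylsilyloxy)-3-(3-methylbut-2-en-1-yl)phenyl]-3-oxo-4-(triethylsilyloxy)pentanoate F2. Pyridinium p-toluenesulfonate in methanol should remove the alkyl triethylsilyl group while the aryl silyl ether stays, giving methyl (4R)-2-(benzyloxy)-5-[4-(tert-butyldimethylsilyloxy)-3-(3-methylbut-2-en-1-yl)phenyl]-4-hydroxy-3-oxopentanoate F3. F3 lactonises with loss of methanol, with a trace of Et3N if needed, and the fallback comes back to the route at 15.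

Step 10 (Suzuki coupling). The phosphate base may exchange the acidic C5 proton of the 4-arylbutenolide, which would erode the configuration. Aqueous base may also hydrolyse the vinylogous acyl triflate back to the tetronic acid or cleave aryl silyl ethers. The fallback is a Negishi coupling, which needs no Brønsted base. It sets out from 16. (4-Bromophenoxy)(tert-butyl)dimethylsilane and magnesium in THF give [4-(tert-butyldimethylsilyloxy)phenyl]magnesium bromide F4. Transmetalation with ZnCl2 gives [4-(tert-butyldimethylsilyloxy)phenyl]zinc chloride F5. F5 is coupled with 16 under Pd(PPh3)4 in THF at rt, and the fallback comes back to the route at 18.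

Step 11 (debenzylation). HCl may add to the prenyl double bond, the benzyl cation may alkylate the alkene or the arenes, and the Lewis acid may partly cleave the aryl silyl ethers. The fallback is catalytic transfer hydrogenolysis, which uses no Lewis acid. It sets out from 18 and uses Pd/C with 1,4-cyclohexadiene in EtOAc/EtOH at rt. The benzyl ether of the acidic enol should be cleaved much faster than the trisubstituted alkene is reduced, so the reaction is followed closely and stopped at full conversion. It comes back to the route at 20 and makes no new compound (F0).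

**Further compounds**
F1 | step 8 | methyl (R)-3-[4-(tert-butyldimethylsilyloxy)-3-(3-methylbut-2-en-1-yl)phenyl]-2-(triethylsilyloxy)propanoate | CC(C)=CCc1cc(C[C@@H](O[Si](CC)(CC)CC)C(=O)OC)ccc1O[Si](C)(C)C(C)(C)C
F2 | step 8 | methyl (4R)-2-(benzyloxy)-5-[4-(tert-butyldimethylsilyloxy)-3-(3-methylbut-2-en-1-yl)phenyl]-3-oxo-4-(triethylsilyloxy)pentanoate | CC(C)=CCc1cc(C[C@@H](O[Si](CC)(CC)CC)C(=O)C(OCc2ccccc2)C(=O)OC)ccc1O[Si](C)(C)C(C)(C)C
F3 | step 8 | methyl (4R)-2-(benzyloxy)-5-[4-(tert-butyldimethylsilyloxy)-3-(3-methylbut-2-en-1-yl)phenyl]-4-hydroxy-3-oxopentanoate | CC(C)=CCc1cc(C[C@@H](O)C(=O)C(OCc2ccccc2)C(=O)OC)ccc1O[Si](C)(C)C(C)(C)C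
F4 | step 10 | [4-(tert-butyldimethylsilyloxy)phenyl]magnesium bromide | CC(C)(C)[Si](C)(C)Oc1ccc([Mg]Br)cc1
F5 | step 10 | [4-(tert-butyldimethylsilyloxy)phenyl]zinc chloride | CC(C)(C)[Si](C)(C)Oc1ccc([Zn]Cl)cc1
F0 | step 11 | none | none
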